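- I decide to judge this pair by what each exchange costs in incoming ligand, and only then by how fast the clocks run.

| flask | starting complex | incoming ligand | temperature | remark | time |
|---|---|---|---|---|---|
| grey | 0.034 M (in portions, 2) | 2 equiv | 65 °C | run made earlier; portions every 30 min |  |
| ochre | 0.075 M (in portions, 2) | 2 equiv | 80 °C | run made earlier; portions every 30 min |  |
| amber | 0.050 M (in portions, 2) | 1 equiv | 65 °C | run made earlier; portions every 30 min |  |
| theta | 0.050 M (in portions, 2) | 2.00 equiv | 80 °C | the portions of starting complex follow each other after 30 min, the first at the start | 1.0 h |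
| alpha | 0.050 M | 2.00 equiv | 80 °C | everything together at the start | 1.0 h |

- grey (time / min: complex with two exchanged / %, starting complex / %): 6.00: 0.2, 47.8; 20.0: 1.0, 44.3; 30.0: 2.3, 43.9; 50.0: 4.1, 84.7; 80.0: 9.1, 78.0
- ochre (time / min: complex with two exchanged / %, starting complex / %): 8.00: 3.8, 37.9; 15.0: 12.4, 29.5; 20.0: 15.0, 25.9; 30.0: 19.7, 18.3; 40.0: 27.9, 59.5
- amber (time / min: complex with two exchanged / %, starting complex / %): 6.00: 0.5, 48.0; 10.0: 0, 48.1; 20.0: 0, 48.1; 40.0: 1.5, 92.4; 80.0: 3.9, 83.8

(readings scatter by 1 percentage point)



1. the flask that ends with the higher amount of complex with two exchanged, in percent of the starting complex charged, or "neither" when 2 percentage points or less lies between them (theta / alpha / neither)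
2. final complex with two exchanged, as a percentage of the starting complex charged, in theta
3. final complex with two exchanged, as a percentage of the starting complex charged, in alpha

- On the first rung of my ladder, ochre's readings show complex with two exchanged forming at 0.0445 min⁻¹ per unit of complex with one exchanged, taken as the missing balance. Scaled in proportion to ligand, this gives alpha a half-life of 23.3 min.
- On the next rung, ochre's first portion of starting complex falls at an average apparent constant of 0.0335 min⁻¹, which scales to 31.0 min in alpha, slower than the first rung.
- That half-life is about theta's delay of 30 min, so I expect alpha ahead of theta by more than the margin.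
- Ochre's second portion falls at 0.0138 min⁻¹, so about 41.2% of the ligand seems free by then.
- I call the ligand price of an exchange 1.96 equiv: free ligand lost per exchange made per complex, a reading with its scatter.
- The charge then buys a mark of 50.9% complex with two exchanged, and alpha has 1.94 half-lives to approach it.
- The forecast gives alpha, with 31% for theta and 43% for alpha, on the ground “Delaying half the complex costs reaction time”.
- The flasks give 30.8% in theta and 36.6% in alpha, so alpha leads, 6.4 percentage points below the forecast's alpha.

    leaving ligand + incoming ligand ⇌ idle adduct, settled at all times (K = 75.0 M⁻¹, ΔH = −36.0 kJ mol⁻¹)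
    complex with one exchanged + incoming ligand ⇌ leaving ligand + complex with two exchanged (K = 42.0, k = 0.0135 M⁻¹ s⁻¹, Ea = 72.0 kJ mol⁻¹, ΔH = −81.0 kJ mol⁻¹)
    starting complex + incoming ligand ⇌ leaving ligand + complex with one exchanged (K = 0.380, k = 0.00467 M⁻¹ s⁻¹, Ea = 89.0 kJ mol⁻¹, ΔH = −46.0 kJ mol⁻¹)
    (constants at 80 °C)

- Alpha is not at rest after 1.0 h: at 10.0 h it holds 58.9% complex with two exchanged, as does theta with 58.9%, while alpha's starting complex stands at 36.5% and its ligand at 11.1%. That is above my mark, and alpha's price reckoned from those amounts is 1.45 equiv.
- For the neighbour like alpha kept at 95 °C, I carry over the price read in ochre at 80 °C as a trial, which gives a mark of 50.9%; the flask gives 49.1% at 1.00 h, with 44.2% starting complex and 22% of its ligand left and a price reckoned from those amounts of 1.49 equiv, so the nearness of mark and flask is no check.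

All runs were computed for substances that don't exist, noise included.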